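**Plan**

- Retrosynthesis cuts the C2–Br and C3–Br bonds first (electrophilic bromination), then the C4–Br and C6–Br bonds (each traced back to an aryl C–O triflate), then the C3–C3a bond of the pyrrole ring, and last the C7a–N1 bond.
- Forward: phloroglucinol is aminated with N-methylaminoacetaldehyde dimethyl acetal (C7a–N1), acid closes the pyrrole ring (C3–C3a) onto the symmetric aminoresorcinol, both phenols are triflated, both C–OTf groups are exchanged for C–Br under palladium catalysis, and NBS brominates C3, then C2.
- Enabling feature: on the benzo ring, N1 (at C7a), Br at C4 and Br at C6 stand in a 1,3,5-relationship. Electrophilic bromination of an indole does not reach C4 or C6, but this is the oxygen pattern of phloroglucinol, so two of its oxygens become the triflates that bring the bromines in.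
- The benzene ring is bought; the pyrrole ring is the only ring made (step 2); the key step closes no ring.
- The target is planar and has no stereocentre, so there is no stereochemistry to set or protect.

Key step: step 4

**Route**

Step 1
Reactants: 1 phloroglucinol; 2 (methylamino)acetaldehyde dimethyl acetal
Product: 3 5-[(2,2-dimethoxyethyl)(methyl)amino]benzene-1,3-diol
Conditions: 2 (1.05 equiv), degassed DMF–toluene, rt → 40 °C, Ar
Reagents that add atoms: none
Why: Phloroglucinol reacts through its keto tautomer, so the secondary amine condenses at one ring carbon with loss of water to give the aromatic vinylogous amide (a sulfite-free Bucherer-type phenol-to-amine exchange, i.e. enaminone formation), and the reaction should stop after one exchange because the aminoresorcinol is far less ketonic than phloroglucinol.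

Step 2
Reactants: 3 5-[(2,2-dimethoxyethyl)(methyl)amino]benzene-1,3-diol
Product: 5 1-methylindole-4,6-diol, via 3-methoxy-1-methylindoline-4,6-diol 4 (not isolated)
Conditions: slow addition of 3 to TFA (10 equiv) in degassed CH2Cl2 (high dilution), 0 °C → rt, Ar; degassed aq NaHCO3 work-up, crude used at once
Reagents that add atoms: none
Why: TFA ionises the acetal to an oxocarbenium ion that is captured by the ring carbon ortho to nitrogen (ortho and para to the two hydroxyls) in an intramolecular Friedel–Crafts alkylation, and acid-promoted loss of methanol from indoline 4 aromatises the pyrrole ring (aminoacetal indole synthesis of the Nordlander type); the two ortho carbons are equivalent by symmetry, so only the 4,6-dioxygenated indole can result.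

Step 3
Reactants: 5 1-methylindole-4,6-diol
Product: 8 1-methylindole-4,6-diyl bis(trifluoromethanesulfonate), via 6-hydroxy-1-methylindol-4-yl triflate 6 (not isolated), via 4-hydroxy-1-methylindol-6-yl triflate 7 (not isolated)
Conditions: PhNTf2 (2.3 equiv), Et3N (3 equiv), DMAP (cat.), CH2Cl2, 0 °C → rt, Ar
Reagents that add atoms: N-phenylbis(trifluoromethanesulfonimide), O=S(=O)(N(c1ccccc1)S(=O)(=O)C(F)(F)F)C(F)(F)F
Why: O-Sulfonylation of the two phenoxides with the mild triflyl donor PhNTf2, which reacts at oxygen and should leave the nucleophilic C3, C5 and C7 carbons of the electron-rich indole untouched; whichever mono-triflate (6 or 7) forms first is triflated again to 8.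

Step 4
Reactants: 8 1-methylindole-4,6-diyl bis(trifluoromethanesulfonate)
Product: 11 4,6-dibromo-1-methylindole, via 6-bromo-1-methylindol-4-yl triflate 9 (not isolated), via 4-bromo-1-methylindol-6-yl triflate 10 (not isolated)
Conditions: Pd2(dba)3 (cat.), t-BuBrettPhos (cat.), KBr (6 equiv), KF (1 equiv), 1,4-dioxane, 130 °C, sealed tube, Ar
Reagents that add atoms: potassium bromide, [K+].[Br-]
Why: Ligated Pd(0) inserts into a C–OTf bond of 8, the triflate on palladium(II) is replaced by bromide from KBr, and the bulk of t-BuBrettPhos makes C–Br reductive elimination from the ArPd(L)Br complex feasible; the cycle then runs a second time on whichever bromo triflate (9 or 10) forms first, so both paths converge on 11. The closest known reaction type is the palladium/bulky-biarylphosphine-catalysed conversion of aryl triflates into aryl bromides, applied here twice on one arene. No ring closes and no stereocentre forms; the bonds made are C4–Br and C6–Br. The step needs complete double exchange without hydrodehalogenation, S–O cleavage to the phenol, or arylation of the indole C2/C3 positions by an arylpalladium intermediate. A large excess of bromide keeps palladium(II) as the bromide and makes re-insertion into product C–Br bonds degenerate, the N-methyl group removes the N–H that could bind palladium, and the absence of carbonate or carboxylate base disfavours C–H palladation. Bromide cannot displace triflate directly on this electron-rich arene, which is why the metal cycle is needed.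

Step 5
Reactants: 11 4,6-dibromo-1-methylindole
Product: 13 2,3,4,6-tetrabromo-1-methylindole, via 3,4,6-tribromo-1-methylindole 12 (not isolated)
Conditions: NBS (2.05 equiv), THF, −78 °C → rt, dark
Reagents that add atoms: N-bromosuccinimide, O=C1CCC(=O)N1Br
Why: Electrophilic aromatic substitution on the pyrrole ring, the only electron-rich part left in 11: the first equivalent of NBS should brominate C3 to give 12 and the second C2, as in the known 2,3-dibromination of N-alkylindoles, while the benzo ring is deactivated by its two bromines and C5/C7 are each flanked by substituents.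

**Compound list**

1 | phloroglucinol (benzene-1,3,5-triol) | Oc1cc(O)cc(O)c1 | starting material
2 | (methylamino)acetaldehyde dimethyl acetal (2,2-dimethoxy-N-methylethanamine) | CNCC(OC)OC | starting material
3 | 5-[(2,2-dimethoxyethyl)(methyl)amino]benzene-1,3-diol | CN(CC(OC)OC)c1cc(O)cc(O)c1 | intermediate
4 | 3-methoxy-1-methylindoline-4,6-diol (racemic, not isolated) | CN1CC(OC)c2c(O)cc(O)cc21 | intermediate
5 | 1-methylindole-4,6-diol | Cn1ccc2c(O)cc(O)cc21 | intermediate
6 | 6-hydroxy-1-methylindol-4-yl trifluoromethanesulfonate (not isolated) | Cn1ccc2c(OS(=O)(=O)C(F)(F)F)cc(O)cc21 | intermediate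
7 | 4-hydroxy-1-methylindol-6-yl trifluoromethanesulfonate (not isolated) | Cn1ccc2c(O)cc(OS(=O)(=O)C(F)(F)F)cc21 | intermediate
8 | 1-methylindole-4,6-diyl bis(trifluoromethanesulfonate) | Cn1ccc2c(OS(=O)(=O)C(F)(F)F)cc(OS(=O)(=O)C(F)(F)F)cc21 | intermediate
9 | 6-bromo-1-methylindol-4-yl trifluoromethanesulfonate (not isolated) | Cn1ccc2c(OS(=O)(=O)C(F)(F)F)cc(Br)cc21 | intermediate
10 | 4-bromo-1-methylindol-6-yl trifluoromethanesulfonate (not isolated) | Cn1ccc2c(Br)cc(OS(=O)(=O)C(F)(F)F)cc21 | intermediate
11 | 4,6-dibromo-1-methylindole | Cn1ccc2c(Br)cc(Br)cc21 | intermediate
12 | 3,4,6-tribromo-1-methylindole (not isolated) | Cn1cc(Br)c2c(Br)cc(Br)cc21 | intermediate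
13 | 2,3,4,6-tetrabromo-1-methylindole | Cn1c(Br)c(Br)c2c(Br)cc(Br)cc21 | target

**Step count and risks**

Total step count: 5. Longest linear sequence: 5 steps, from phloroglucinol 1.

Steps most likely to fail, riskiest first:

1. Step 2 (pyrrole ring closure). The oxocarbenium ion may attack the very electron-rich ring of a second molecule, at the carbon between the two hydroxyls, and give oligomers instead of closing the ring. The unprotected dihydroxyindole may also self-condense in acid or oxidise in air before it can be triflated. Fallback, setting out from 3: both phenols are silylated (TIPSCl, imidazole, DMF) to N-(2,2-dimethoxyethyl)-N-methyl-3,5-bis(triisopropylsilyloxy)aniline F1, in which the bulky silyl groups shield the carbon between the oxygens. The same acid closure (TFA, CH2Cl2, 0 °C) should then pass through 3-methoxy-1-methyl-4,6-bis(triisopropylsilyloxy)indoline F2 (not isolated) to 1-methyl-4,6-bis(triisopropylsilyloxy)indole F3, a robust compound that can be chromatographed. Fluoride-triggered desilylative triflation (CsF, PhNTf2, DME, rt) converts F3 directly into bis-triflate 8, so that the free diol 5 never accumulates. The fallback returns to the route at 8.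

2. Step 4 (double triflate-to-bromide exchange). The exchange may stall after the first triflate, the arylpalladium intermediates may be reduced (hydrodehalogenation), fluoride may cleave the S–O bond to the phenol, or an arylpalladium species may arylate C2/C3 of another indole and lead to oligomers. Fallback, setting out from 8: double Miyaura borylation (PdCl2(dppf), B2pin2, KOAc, dioxane, 80 °C) gives 1-methyl-4,6-bis(4,4,5,5-tetramethyl-1,3,2-dioxaborolan-2-yl)indole F4. Copper(II) bromide mediated bromodeboronation (excess CuBr2, MeOH–H2O, 80 °C) then replaces both boryl groups and, with the excess, is expected to brominate C3–H as well, delivering tribromide 12. Any tetrabromide formed at this stage is the target itself. The fallback returns to the route at 12, which one equivalent of NBS (second half of step 5) takes to 13.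

3. Step 5 (2,3-dibromination). Peri strain between C3–Br and C4–Br may slow the second bromination, so that the second equivalent attacks the benzo ring (C7 or C5) instead of C2, or HBr traces may cause migration or loss of the C3 bromine and give mixtures. Fallback, setting out from 11: iridium-catalysed C–H borylation ([Ir(OMe)(cod)]2, dtbpy, B2pin2, THF, 60 °C) should be selective for C2, since C3 is peri to C4–Br and C5 and C7 are flanked, and give 4,6-dibromo-1-methyl-2-(4,4,5,5-tetramethyl-1,3,2-dioxaborolan-2-yl)indole F5. Bromodeboronation with CuBr2 (MeOH–H2O, 80 °C) gives 2,4,6-tribromo-1-methylindole F6, and one equivalent of NBS (THF, 0 °C) brominates the only free pyrrole position, C3. Concurrent C3 bromination by copper(II) bromide would lead to the same product. The fallback returns to the route at 13.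

Further compounds
F1 | step 2 | N-(2,2-dimethoxyethyl)-N-methyl-3,5-bis(triisopropylsilyloxy)aniline | CN(CC(OC)OC)c1cc(O[Si](C(C)C)(C(C)C)C(C)C)cc(O[Si](C(C)C)(C(C)C)C(C)C)c1
F2 | step 2 | 3-methoxy-1-methyl-4,6-bis(triisopropylsilyloxy)indoline (racemic, not isolated) | CN1CC(OC)c2c(O[Si](C(C)C)(C(C)C)C(C)C)cc(O[Si](C(C)C)(C(C)C)C(C)C)cc21
F3 | step 2 | 1-methyl-4,6-bis(triisopropylsilyloxy)indole | Cn1ccc2c(O[Si](C(C)C)(C(C)C)C(C)C)cc(O[Si](C(C)C)(C(C)C)C(C)C)cc21
F4 | step 4 | 1-methyl-4,6-bis(4,4,5,5-tetramethyl-1,3,2-dioxaborolan-2-yl)indole | Cn1ccc2c(B3OC(C)(C)C(C)(C)O3)cc(B3OC(C)(C)C(C)(C)O3)cc21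
F5 | step 5 | 4,6-dibromo-1-methyl-2-(4,4,5,5-tetramethyl-1,3,2-dioxaborolan-2-yl)indole | Cn1c(B3OC(C)(C)C(C)(C)O3)cc2c(Br)cc(Br)cc21
F6 | step 5 | 2,4,6-tribromo-1-methylindole | Cn1c(Br)cc2c(Br)cc(Br)cc21
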